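## The problem

Numbering used throughout (briarane numbering): ring A is the cyclohexane C1, C10, C11, C12, C13, C14; ring B is the ten-membered carbocycle C1–C10; ring C is the γ-lactone O–C19(=O)–C17–C8–C7. C15, C16 and C18 are the methyl groups on C1, C5 and C17, and C20 is the exocyclic methylene on C11.

Target 35 is a briarane in which ring A is trans-fused along C1–C10 to ring B, and ring B carries the (5Z)-trisubstituted olefin and ring C. Ring B is the awkward ring: it is a strained medium ring that starts at the quaternary carbon C1, and most closures of it create no stereocentre. There are eight stereocentres: C1 (quaternary), C2 and C14 (a syn-1,3-diol diacetate across C1), C10, C9, C8 (tertiary carbinol), C7 and C17. C1 and C14 can steer C2 only weakly through the quaternary carbon, so C2 is better set on its own. C7 can control C8 and C17 if the lactone is closed onto a C8 ketone from O7. C8 and C1 together can control C9 and C10 if these two centres are made in one cyclic transition state. The sensitive groups are the β-hydroxy-γ-lactone (retro-aldol, dehydration, epimerisable C17), the allylic C7–O bond, the C11(20) exocyclic methylene, and three secondary acetates beside a free tertiary alcohol. The feature that makes the key step possible is the triad C9 carbinol – C10 methine (on the ring fusion, shared by ring A and ring B) – C11=C20 exocyclic methylene. This homoallylic alcohol is the retron of an allylmetal addition to an aldehyde with allylic transposition, so C9–C10 can be the last ring bond made.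

## Retrosynthesis

35 ⇒ 34. No skeletal bond is cut; only the C9 acetate is removed. The C2 and C14 acetates are carried from ring A onwards, so nothing has to be unmasked on the finished hydroxy-lactone. The forward step must acetylate the secondary C9 hydroxyl and leave the tertiary C8 hydroxyl free.

34 ⇒ 32 (through allylchromium 33). The C9–C10 bond of ring B is cut, C9 becomes an aldehyde and C10=C11–C20–Br an allylic bromide on ring A. Compared with cuts at C5=C6 or C6–C7, this one removes ring B, two stereocentres (C9, C10) and the exocyclic olefin in one operation, and it lets the complete lactone be present before ring closure. Precursor 32 has one ring fewer, and its two halves are joined by a single chain. The forward reaction must be γ-selective, must close a ten-membered ring, and must choose one of four diastereomers.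

32 ⇒ 31 ⇒ 30 ⇒ 12 + 28. The C4–C5 bond is cut (sp3–sp2 coupling of alkylborane 29, made from 12, with iodoalkene 28). This divides the carbon skeleton into two halves of similar size and takes the (5Z) geometry from a preformed iodoalkene instead of from a ring-forming step. The forward steps need a chemoselective hydroboration of the vinyl group of 12 and functional-group changes at C20 and C9 (30 → 31 → 32) that leave the lactone alone.

28 ⇒ 26 ⇒ 25 ⇒ 24 ⇒ 23 ⇒ 21 ⇒ 20 ⇒ 15 ⇒ 14 ⇒ 13. The C8–C17 bond of ring C is cut (intramolecular Reformatsky reaction of bromopropanoate 26 through enolate 27), so C7 relays to C8 and C17 in one event. The C5=C6 bond is cut next (Stork–Zhao olefination of aldehyde 15 with the ylide 19 made from 16). C7 is bought: it is C2 of methyl 3,4-O-isopropylidene-L-threonate 13, whose C3 is sacrificed as the C8 ketone and whose C4 becomes C9. The acid bromide 22 supplies C17, C18 and C19.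

12 ⇒ 11 ⇒ 10 ⇒ 9 ⇒ 8 ⇒ 7 ⇒ 6 ⇒ 5 + 4 (4 from 3, from 1 + 2). The C1–C2 bond is cut: palladium-catalysed addition of dione 5 to alkoxyallene 4 makes the quaternary carbon, the C2 oxygen and the C3=C4 vinyl group together, with C2 set by the catalyst. A desymmetrising reduction of 6 then fixes C14 and C1 (7). The remaining carbonyl (C10) is converted through 10 and 11 into the C10=C11–C20–OH allyl unit of 12. The forward steps must distinguish two diastereotopic carbonyl groups and must move an allylic alcohol without touching the C2 allylic acetate.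

## Roads not taken

Alternative 1: the most obvious route. Cut C5=C6 and close ring B by ring-closing metathesis of diene A1 with the second-generation Grubbs catalyst, after ring A and the lactone are complete. The chosen plan is better for three reasons. A trisubstituted olefin inside a strained ten-membered ring forms slowly and reversibly, with dimers and no guarantee of the (Z) geometry. The C11(20) methylene is a second 1,1-disubstituted olefin that competes for the catalyst. Metathesis creates no stereocentre, so C9 and C10 would have to be set in separate earlier steps. In the chosen route the olefin geometry is fixed in an open chain (steps 12 and 19) and the ring closure itself creates C9 and C10.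

Alternative 2: the biomimetic route. Cut C1–C10 and form it by transannular epoxide–olefin cyclisation of the fourteen-membered epoxy-cembranolide A2, with a Lewis acid or with Cp2TiCl (trivalent titanium). This would deliver the C1–C10 bond, the C2 oxygen and the C11(20) methylene together. The relative configuration of C1, C2 and C10 in 35 demands a cis 1,2-epoxide and an (E)-C10=C11 olefin beside the (Z)-C5=C6 olefin. That is three trisubstituted alkenes of defined geometry in one macrocycle that already holds the lactone. The C14 acetate next to the epoxide would participate or retard opening, and the face selectivity at the quaternary C1 would rest on macrocycle conformation alone. The precursor is as complex as the product.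

Alternative 3: the same C9–C10 bond and the same retron, reached by [2,3]-Wittig ring contraction of the thirteen-membered α-allyloxy ketone A3, in which an enolate at C9 shifts from oxygen to C10. It needs enolisation at C9 in competition with the doubly activated (allylic, α-oxygenated) C7–H, strong base in the presence of acetates, prior construction of a macrocyclic ether, and lactone formation after the strained ring exists. The allylchromium closure uses the same retron under neutral conditions with the lactone already in place.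

Key step: step 22

Assumption: in step 3 the enantiomer of the diphosphine ligand is chosen so that the (R)-ether 6 is formed.

## Steps

Step 1
Reactants: 1 4-methoxybenzyl alcohol; 2 propargyl bromide (3-bromoprop-1-yne)
Product: 3 1-methoxy-4-[(prop-2-yn-1-yloxy)methyl]benzene
Conditions: NaH, Bu4NI (cat.), THF, 0 °C to rt
Reagents that add atoms: none
Why: Williamson etherification of the alkoxide of 1 with a primary propargylic bromide; no stereocentre is involved.

Step 2
Reactants: 3 1-methoxy-4-[(prop-2-yn-1-yloxy)methyl]benzene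
Product: 4 1-methoxy-4-[(propa-1,2-dien-1-yloxy)methyl]benzene
Conditions: KOtBu (0.3 equiv), THF, rt
Reagents that add atoms: none
Why: Base-catalysed propargyl-to-allenyl ether isomerisation (prototropic shift), which stops at the alkoxyallene because the cumulated diene is conjugated with the oxygen lone pair.

Step 3
Reactants: 5 2-methylcyclohexane-1,3-dione; 4 1-methoxy-4-[(propa-1,2-dien-1-yloxy)methyl]benzene
Product: 6 2-[(1R)-1-[(4-methoxyphenyl)methoxy]prop-2-en-1-yl]-2-methylcyclohexane-1,3-dione
Conditions: Pd2(dba)3·CHCl3 (2.5 mol %), trans-N,N'-bis[2-(diphenylphosphino)benzoyl]cyclohexane-1,2-diamine (7.5 mol %; ligand enantiomer chosen for the (R)-ether), PhCO2H (10 mol %), CH2Cl2, rt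
Reagents that add atoms: none
Why: Palladium-catalysed asymmetric addition of a 1,3-dicarbonyl pronucleophile to an alkoxyallene: hydropalladation gives an alkoxy-substituted π-allyl complex that the dione enolate attacks at the oxygen-bearing terminus, so the C1–C2 bond, the quaternary carbon and the C3=C4 vinyl group arise together; C2 is set by the chiral diphosphine, and C1 is not yet stereogenic.

Step 4
Reactants: 6 2-[(1R)-1-[(4-methoxyphenyl)methoxy]prop-2-en-1-yl]-2-methylcyclohexane-1,3-dione
Product: 7 (2R,3S)-3-hydroxy-2-[(1R)-1-[(4-methoxyphenyl)methoxy]prop-2-en-1-yl]-2-methylcyclohexan-1-one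
Conditions: (R)-2-methyl-CBS-oxazaborolidine (20 mol %), catecholborane (1.1 equiv), toluene, −78 °C
Reagents that add atoms: none
Why: Corey–Bakshi–Shibata reduction used as a desymmetrisation: the catalyst (quaternary C1 as large, C13 methylene as small substituent) accepts only the carbonyl group whose catalyst-defined face is also the open face syn to the C15 methyl group, so hydride adds anti to the alkoxyallyl branch and C14 (S, hydroxyl cis to the branch) and C1 are fixed in one event.

Step 5
Reactants: 7 (2R,3S)-3-hydroxy-2-[(1R)-1-[(4-methoxyphenyl)methoxy]prop-2-en-1-yl]-2-methylcyclohexan-1-one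
Product: 8 (2R,3S)-3-hydroxy-2-[(1R)-1-hydroxyprop-2-en-1-yl]-2-methylcyclohexan-1-one
Conditions: DDQ, CH2Cl2/pH 7 buffer (10:1), 0 °C
Reagents that add atoms: none
Why: Oxidative cleavage of the 4-methoxybenzyl ether by DDQ (hydride abstraction, then hydrolysis of the oxocarbenium ion by the water present, which also prevents acetal formation with the C14 hydroxyl); no stereocentre is touched.

Step 6
Reactants: 8 (2R,3S)-3-hydroxy-2-[(1R)-1-hydroxyprop-2-en-1-yl]-2-methylcyclohexan-1-one
Product: 9 (1S,2R)-2-[(1R)-1-acetoxyprop-2-en-1-yl]-2-methyl-3-oxocyclohexyl acetate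
Conditions: Ac2O, DMAP (cat.), pyridine, 0 °C to rt
Reagents that add atoms: acetic anhydride, CC(=O)OC(C)=O
Why: DMAP-catalysed acetylation of both secondary hydroxyl groups installs the C2 and C14 acetates of the target; the β-oxygenated ketone cannot eliminate because C1 carries no hydrogen.

Step 7
Reactants: 9 (1S,2R)-2-[(1R)-1-acetoxyprop-2-en-1-yl]-2-methyl-3-oxocyclohexyl acetate
Product: 10 (1S,2R)-2-[(1R)-1-acetoxyprop-2-en-1-yl]-2-methyl-4-methylidene-3-oxocyclohexyl acetate
Conditions: (CH2O)n, N-methylanilinium trifluoroacetate, THF, reflux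
Reagents that add atoms: formaldehyde (as paraformaldehyde), C=O
Why: α-Methylenation by Mannich condensation and elimination under weakly acidic conditions; C11 is the only enolisable position of the ketone, which brings in C20 regiospecifically.

Step 8
Reactants: 10 (1S,2R)-2-[(1R)-1-acetoxyprop-2-en-1-yl]-2-methyl-4-methylidene-3-oxocyclohexyl acetate
Product: 11 (1S,2R)-2-[(1R)-1-acetoxyprop-2-en-1-yl]-3-hydroxy-2-methyl-4-methylidenecyclohexyl acetate (both epimers at the new carbinol carbon C10)
Conditions: NaBH4, CeCl3·7H2O, MeOH, −40 °C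
Reagents that add atoms: none
Why: Luche 1,2-reduction of the exocyclic enone; the low temperature spares the acetates, and the configuration at C10 is irrelevant because this carbon becomes sp2 in step 9.

Step 9
Reactants: 11 (1S,2R)-2-[(1R)-1-acetoxyprop-2-en-1-yl]-3-hydroxy-2-methyl-4-methylidenecyclohexyl acetate
Product: 12 (1S,2R)-2-[(1R)-1-acetoxyprop-2-en-1-yl]-4-(hydroxymethyl)-2-methylcyclohex-3-en-1-yl acetate
Conditions: Ph3SiOReO3 (2 mol %), Et2O, 0 °C
Reagents that add atoms: none
Why: Oxorhenium-catalysed 1,3-transposition of an allylic alcohol through a [3,3] shift of its perrhenate ester; the equilibrium favours 12 because the exocyclic 1,1-disubstituted alkene becomes an endocyclic trisubstituted one, and the C2 allylic acetate cannot form a perrhenate ester and stays in place.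

Step 10
Reactants: 13 methyl 3,4-O-isopropylidene-L-threonate (methyl (2R)-2-[(4S)-2,2-dimethyl-1,3-dioxolan-4-yl]-2-hydroxyacetate)
Product: 14 methyl (2R)-2-(tert-butyldimethylsilyloxy)-2-[(4S)-2,2-dimethyl-1,3-dioxolan-4-yl]acetate
Conditions: t-BuMe2SiCl, imidazole, DMF, rt
Reagents that add atoms: tert-butyldimethylsilyl chloride, CC(C)(C)[Si](C)(C)Cl
Why: Imidazole-promoted silylation of the secondary hydroxyl group (the future O7), which must be masked during reduction and olefination.

Step 11
Reactants: 14 methyl (2R)-2-(tert-butyldimethylsilyloxy)-2-[(4S)-2,2-dimethyl-1,3-dioxolan-4-yl]acetate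
Product: 15 (2R)-2-(tert-butyldimethylsilyloxy)-2-[(4S)-2,2-dimethyl-1,3-dioxolan-4-yl]acetaldehyde
Conditions: i-Bu2AlH, CH2Cl2, −78 °C; Rochelle salt work-up
Reagents that add atoms: none
Why: Partial reduction of the ester, which stops at the aldehyde stage because the tetrahedral aluminium hemiacetal is stable at −78 °C; the aldehyde is used at once to avoid epimerisation of the future C7.

Step 12
Reactants: 15 (2R)-2-(tert-butyldimethylsilyloxy)-2-[(4S)-2,2-dimethyl-1,3-dioxolan-4-yl]acetaldehyde; 16 ethyltriphenylphosphonium iodide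
Product: 20 tert-butyl{[(1S,2Z)-1-[(4S)-2,2-dimethyl-1,3-dioxolan-4-yl]-3-iodobut-2-en-1-yl]oxy}dimethylsilane, via ethylidene ylide 17 (not isolated), via iodophosphonium salt 18 (not isolated), via iodo ylide 19 (not isolated)
Conditions: 16, n-BuLi, THF, 0 °C; I2, −78 °C; NaN(SiMe3)2, −78 °C; then 15, −78 to −20 °C
Reagents that add atoms: iodine, II
Why: Stork–Zhao olefination: the α-iodo ylide 19 reacts with the aldehyde under kinetic control to give the (Z)-iodoalkene (iodine cis to C7), which brings in C5, C6 and C16 and fixes the later ring B olefin geometry; the low temperature preserves the C7 centre.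

Step 13
Reactants: 20 tert-butyl{[(1S,2Z)-1-[(4S)-2,2-dimethyl-1,3-dioxolan-4-yl]-3-iodobut-2-en-1-yl]oxy}dimethylsilane
Product: 21 (1S,2Z)-1-[(4S)-2,2-dimethyl-1,3-dioxolan-4-yl]-3-iodobut-2-en-1-ol
Conditions: Bu4NF, THF, 0 °C
Reagents that add atoms: none
Why: Fluoride-induced cleavage of the silyl ether; the acetonide and the iodoalkene are inert to fluoride.

Step 14
Reactants: 21 (1S,2Z)-1-[(4S)-2,2-dimethyl-1,3-dioxolan-4-yl]-3-iodobut-2-en-1-ol; 22 2-bromopropanoyl bromide (racemic)
Product: 23 (1S,2Z)-1-[(4S)-2,2-dimethyl-1,3-dioxolan-4-yl]-3-iodobut-2-en-1-yl 2-bromopropanoate (both epimers at the bromine-bearing carbon)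
Conditions: pyridine, CH2Cl2, 0 °C
Reagents that add atoms: none
Why: O-Acylation by the acid bromide places C17, C18 and C19 on O7; the bromine-bearing carbon is stereorandom and is erased in step 18.

Step 15
Reactants: 23 (1S,2Z)-1-[(4S)-2,2-dimethyl-1,3-dioxolan-4-yl]-3-iodobut-2-en-1-yl 2-bromopropanoate
Product: 24 (2S,3S,4Z)-1,2-dihydroxy-5-iodohex-4-en-3-yl 2-bromopropanoate
Conditions: AcOH/H2O (4:1), 40 °C
Reagents that add atoms: none
Why: Acid-catalysed hydrolysis of the isopropylidene acetal; the acidic medium avoids the acyl migration from O7 that an alkoxide would trigger.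

Step 16
Reactants: 24 (2S,3S,4Z)-1,2-dihydroxy-5-iodohex-4-en-3-yl 2-bromopropanoate
Product: 25 (2S,3S,4Z)-2-hydroxy-5-iodo-1-[(triethylsilyl)oxy]hex-4-en-3-yl 2-bromopropanoate
Conditions: Et3SiCl, imidazole, CH2Cl2, −78 to −40 °C
Reagents that add atoms: chlorotriethylsilane, CC[Si](Cl)(CC)CC
Why: Sterically controlled silylation of the primary hydroxyl group (C9) in preference to the secondary one at low temperature.

Step 17
Reactants: 25 (2S,3S,4Z)-2-hydroxy-5-iodo-1-[(triethylsilyl)oxy]hex-4-en-3-yl 2-bromopropanoate
Product: 26 (3S,4Z)-5-iodo-2-oxo-1-[(triethylsilyl)oxy]hex-4-en-3-yl 2-bromopropanoate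
Conditions: Dess–Martin periodinane, NaHCO3, CH2Cl2, 0 °C to rt
Reagents that add atoms: none
Why: Dess–Martin oxidation of the secondary alcohol to the C8 ketone under buffered, non-basic conditions, so the allylic and α-acyloxy C7–H is not enolised.

Step 18
Reactants: 26 (3S,4Z)-5-iodo-2-oxo-1-[(triethylsilyl)oxy]hex-4-en-3-yl 2-bromopropanoate
Product: 28 (3R,4R,5S)-4-hydroxy-5-[(1Z)-2-iodoprop-1-en-1-yl]-3-methyl-4-{[(triethylsilyl)oxy]methyl}oxolan-2-one, via samarium enolate 27 (not isolated)
Conditions: SmI2 (2.2 equiv), THF, −78 °C; aq. NH4Cl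
Reagents that add atoms: none
Why: Samarium diiodide-mediated intramolecular Reformatsky reaction: two-electron reduction of the C–Br bond gives the trivalent samarium enolate 27, which is delivered to the C8 ketone from the side of O7; the ketone reacts in the rotamer with C7–H eclipsing the C8–C9 bond, so the new hydroxyl ends cis to the alkenyl group, and the C18 methyl group should settle trans to the bulky silyloxymethyl arm (C17), both as in the target.

Step 19
Reactants: 12 (1S,2R)-2-[(1R)-1-acetoxyprop-2-en-1-yl]-4-(hydroxymethyl)-2-methylcyclohex-3-en-1-yl acetate; 28 (3R,4R,5S)-4-hydroxy-5-[(1Z)-2-iodoprop-1-en-1-yl]-3-methyl-4-{[(triethylsilyl)oxy]methyl}oxolan-2-one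
Product: 30 2,14-diacetoxy-8,20-dihydroxy-9-(triethylsilyloxy)-9,10-secobriara-5Z,10-dien-19,7-olide (configuration at C1 C2 C7 C8 C14 C17 as in 35), via alkylborane 29 (not isolated)
Conditions: 12, 9-BBN-H (2.2 equiv), THF, 0 °C to rt; then 28, Pd(dppf)Cl2 (10 mol %), AsPh3, Cs2CO3, DMF/H2O, rt
Reagents that add atoms: none
Why: Anti-Markovnikov hydroboration of the monosubstituted vinyl group by 9-BBN-H (the trisubstituted ring alkene does not react and the hydroxyl only forms a borinate) followed by B-alkyl Suzuki–Miyaura coupling of 29 with the iodoalkene with retention of geometry forms the C4–C5 bond and the (Z)-C5=C6 olefin; no stereocentre is created.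

Step 20
Reactants: 30 2,14-diacetoxy-8,20-dihydroxy-9-(triethylsilyloxy)-9,10-secobriara-5Z,10-dien-19,7-olide
Product: 31 2,14-diacetoxy-20-bromo-8-hydroxy-9-(triethylsilyloxy)-9,10-secobriara-5Z,10-dien-19,7-olide
Conditions: CBr4, PPh3, 2,6-lutidine, CH2Cl2, 0 °C
Reagents that add atoms: carbon tetrabromide, BrC(Br)(Br)Br
Why: Appel bromination of the only primary hydroxyl group; the tertiary C8 hydroxyl is too hindered to be substituted and 2,6-lutidine protects the silyl ether from HBr.

Step 21
Reactants: 31 2,14-diacetoxy-20-bromo-8-hydroxy-9-(triethylsilyloxy)-9,10-secobriara-5Z,10-dien-19,7-olide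
Product: 32 2,14-diacetoxy-20-bromo-8-hydroxy-9-oxo-9,10-secobriara-5Z,10-dien-19,7-olide
Conditions: (COCl)2, DMSO, CH2Cl2, −78 to −40 °C; Et3N, −78 to 0 °C
Reagents that add atoms: none
Why: Swern oxidation applied directly to a primary triethylsilyl ether: the chlorosulfonium ion exchanges the unhindered O–Si bond for the alkoxysulfonium ion, which collapses to the aldehyde on addition of Et3N; C8 is fully substituted, so the α-hydroxy aldehyde cannot epimerise.

Step 22
Reactants: 32 2,14-diacetoxy-20-bromo-8-hydroxy-9-oxo-9,10-secobriara-5Z,10-dien-19,7-olide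
Product: 34 2,14-diacetoxy-8,9-dihydroxybriara-5Z,11(20)-dien-19,7-olide, via allylchromium species 33 (not isolated)
Conditions: CrCl2 (10 equiv), THF, 25 °C, final concentration 0.002 M, 32 added over 12 h by syringe pump
Reagents that add atoms: none
Why: Two equivalents of CrCl2 reduce the allylic C20–Br bond to the σ-allyl species of trivalent chromium 33, which adds through its γ-carbon C10 to the tethered C9 aldehyde in a six-membered chair transition state with allylic transposition, so the ring A olefin becomes the C11(20) exocyclic methylene. The closest known reaction type is the intramolecular Nozaki–Hiyama allylation of ω-formyl allylic bromides, an established closure of ten- to fourteen-membered carbocycles. Ring B is closed by a 10-exo-trig addition to the carbonyl group; in the chair C8 and C1 are both equatorial, hence gauche about the new C9–C10 bond, a torsion a ten-membered ring accommodates well. C9 against C10: ring A locks C1 trans to the CH2Cr group of the allyl unit, so the chair delivers the anti relationship between the C9 hydroxyl and C1 that the target has. C9 against C8: chromium does not chelate the tertiary hydroxyl, the aldehyde reacts in the Cornforth/Felkin–Anh rotamer with C=O anti to the C8–O bond, and the nucleophile enters anti to C7 on the side of C17, as the extended tether between C7 and C10 also requires. C10 against C1: the aldehyde reaches C10 on the face of the C15 methyl group, anti to the larger C2 branch from which the tether leaves pseudo-equatorially, which gives the trans ring fusion. The step needs γ- over α-attack (general for allylchromium reagents), aldehyde selectivity over lactone and acetates (divalent chromium leaves esters untouched) and cyclisation over oligomerisation, which high dilution and slow addition secure.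

Step 23
Reactants: 34 2,14-diacetoxy-8,9-dihydroxybriara-5Z,11(20)-dien-19,7-olide
Product: 35 (1S,2R,5Z,7S,8S,9R,10S,14S,17R)-2,9,14-triacetoxy-8-hydroxybriara-5,11(20)-dien-19,7-olide (CNP0187723.2)
Conditions: Ac2O, DMAP (cat.), pyridine, rt
Reagents that add atoms: acetic anhydride, CC(=O)OC(C)=O
Why: DMAP-catalysed acetylation of the secondary C9 hydroxyl group; the tertiary C8 hydroxyl, flanked by three carbon substituents, is not acylated under these conditions.

## Compound list

1 | 4-methoxybenzyl alcohol | COc1ccc(CO)cc1 | starting material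
2 | propargyl bromide | BrCC#C | starting material
3 | 1-methoxy-4-[(prop-2-yn-1-yloxy)methyl]benzene | COc1ccc(COCC#C)cc1 | intermediate
4 | 1-methoxy-4-[(propa-1,2-dien-1-yloxy)methyl]benzene | COc1ccc(COC=C=C)cc1 | intermediate
5 | 2-methylcyclohexane-1,3-dione | CC1C(=O)CCCC1=O | starting material
6 | 2-[(1R)-1-[(4-methoxyphenyl)methoxy]prop-2-en-1-yl]-2-methylcyclohexane-1,3-dione | O=C1CCCC(=O)C1(C)[C@H](OCc1ccc(OC)cc1)C=C | intermediate
7 | (2R,3S)-3-hydroxy-2-[(1R)-1-[(4-methoxyphenyl)methoxy]prop-2-en-1-yl]-2-methylcyclohexan-1-one | O=C1CCC[C@H](O)[C@]1(C)[C@H](OCc1ccc(OC)cc1)C=C | intermediate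
8 | (2R,3S)-3-hydroxy-2-[(1R)-1-hydroxyprop-2-en-1-yl]-2-methylcyclohexan-1-one | O=C1CCC[C@H](O)[C@]1(C)[C@H](O)C=C | intermediate
9 | (1S,2R)-2-[(1R)-1-acetoxyprop-2-en-1-yl]-2-methyl-3-oxocyclohexyl acetate | O=C1CCC[C@H](OC(C)=O)[C@]1(C)[C@H](OC(C)=O)C=C | intermediate
10 | (1S,2R)-2-[(1R)-1-acetoxyprop-2-en-1-yl]-2-methyl-4-methylidene-3-oxocyclohexyl acetate | O=C1C(=C)CC[C@H](OC(C)=O)[C@]1(C)[C@H](OC(C)=O)C=C | intermediate
11 | (1S,2R)-2-[(1R)-1-acetoxyprop-2-en-1-yl]-3-hydroxy-2-methyl-4-methylidenecyclohexyl acetate, both epimers at the carbinol carbon C10 | OC1C(=C)CC[C@H](OC(C)=O)[C@]1(C)[C@H](OC(C)=O)C=C | intermediate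
12 | (1S,2R)-2-[(1R)-1-acetoxyprop-2-en-1-yl]-4-(hydroxymethyl)-2-methylcyclohex-3-en-1-yl acetate | OCC1=C[C@@](C)([C@H](OC(C)=O)C=C)[C@@H](OC(C)=O)CC1 | intermediate
13 | methyl 3,4-O-isopropylidene-L-threonate | COC(=O)[C@H](O)[C@@H]1COC(C)(C)O1 | starting material
14 | methyl (2R)-2-(tert-butyldimethylsilyloxy)-2-[(4S)-2,2-dimethyl-1,3-dioxolan-4-yl]acetate | COC(=O)[C@H](O[Si](C)(C)C(C)(C)C)[C@@H]1COC(C)(C)O1 | intermediate
15 | (2R)-2-(tert-butyldimethylsilyloxy)-2-[(4S)-2,2-dimethyl-1,3-dioxolan-4-yl]acetaldehyde | O=C[C@H](O[Si](C)(C)C(C)(C)C)[C@@H]1COC(C)(C)O1 | intermediate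
16 | ethyltriphenylphosphonium iodide | CC[P+](c1ccccc1)(c1ccccc1)c1ccccc1.[I-] | starting material
17 | ethylidenetriphenylphosphorane | CC=P(c1ccccc1)(c1ccccc1)c1ccccc1 | intermediate
18 | (1-iodoethyl)triphenylphosphonium iodide | CC(I)[P+](c1ccccc1)(c1ccccc1)c1ccccc1.[I-] | intermediate
19 | (1-iodoethylidene)triphenylphosphorane | CC(I)=P(c1ccccc1)(c1ccccc1)c1ccccc1 | intermediate
20 | tert-butyl{[(1S,2Z)-1-[(4S)-2,2-dimethyl-1,3-dioxolan-4-yl]-3-iodobut-2-en-1-yl]oxy}dimethylsilane | I/C(C)=C\[C@H](O[Si](C)(C)C(C)(C)C)[C@@H]1COC(C)(C)O1 | intermediate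
21 | (1S,2Z)-1-[(4S)-2,2-dimethyl-1,3-dioxolan-4-yl]-3-iodobut-2-en-1-ol | I/C(C)=C\[C@H](O)[C@@H]1COC(C)(C)O1 | intermediate
22 | 2-bromopropanoyl bromide (racemic) | CC(Br)C(=O)Br | starting material
23 | (1S,2Z)-1-[(4S)-2,2-dimethyl-1,3-dioxolan-4-yl]-3-iodobut-2-en-1-yl 2-bromopropanoate, both epimers at CHBr | I/C(C)=C\[C@H](OC(=O)C(C)Br)[C@@H]1COC(C)(C)O1 | intermediate
24 | (2S,3S,4Z)-1,2-dihydroxy-5-iodohex-4-en-3-yl 2-bromopropanoate | I/C(C)=C\[C@H](OC(=O)C(C)Br)[C@@H](O)CO | intermediate
25 | (2S,3S,4Z)-2-hydroxy-5-iodo-1-[(triethylsilyl)oxy]hex-4-en-3-yl 2-bromopropanoate | I/C(C)=C\[C@H](OC(=O)C(C)Br)[C@@H](O)CO[Si](CC)(CC)CC | intermediate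
26 | (3S,4Z)-5-iodo-2-oxo-1-[(triethylsilyl)oxy]hex-4-en-3-yl 2-bromopropanoate | I/C(C)=C\[C@H](OC(=O)C(C)Br)C(=O)CO[Si](CC)(CC)CC | intermediate
27 | O-bound diiodosamarium enolate of the propanoate of 26 (trivalent samarium) | I/C(C)=C\[C@H](OC(O[Sm](I)I)=CC)C(=O)CO[Si](CC)(CC)CC | intermediate
28 | (3R,4R,5S)-4-hydroxy-5-[(1Z)-2-iodoprop-1-en-1-yl]-3-methyl-4-{[(triethylsilyl)oxy]methyl}oxolan-2-one | I/C(C)=C\[C@@H]1OC(=O)[C@H](C)[C@@]1(O)CO[Si](CC)(CC)CC | intermediate
29 | B-alkyl-9-borabicyclo[3.3.1]nonane from 12 (boron on C4; C20 hydroxyl as its 9-BBN borinate) | O(CC1=C[C@@](C)([C@H](OC(C)=O)CCB2C3CCCC2CCC3)[C@@H](OC(C)=O)CC1)B1C2CCCC1CCC2 | intermediate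
30 | 2,14-diacetoxy-8,20-dihydroxy-9-(triethylsilyloxy)-9,10-secobriara-5Z,10-dien-19,7-olide | OCC1=C[C@@](C)([C@H](OC(C)=O)CC/C(C)=C\[C@@H]2OC(=O)[C@H](C)[C@@]2(O)CO[Si](CC)(CC)CC)[C@@H](OC(C)=O)CC1 | intermediate
31 | 2,14-diacetoxy-20-bromo-8-hydroxy-9-(triethylsilyloxy)-9,10-secobriara-5Z,10-dien-19,7-olide | BrCC1=C[C@@](C)([C@H](OC(C)=O)CC/C(C)=C\[C@@H]2OC(=O)[C@H](C)[C@@]2(O)CO[Si](CC)(CC)CC)[C@@H](OC(C)=O)CC1 | intermediate
32 | 2,14-diacetoxy-20-bromo-8-hydroxy-9-oxo-9,10-secobriara-5Z,10-dien-19,7-olide | BrCC1=C[C@@](C)([C@H](OC(C)=O)CC/C(C)=C\[C@@H]2OC(=O)[C@H](C)[C@@]2(O)C=O)[C@@H](OC(C)=O)CC1 | intermediate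
33 | C20 dichlorochromium allyl derivative of 32 (trivalent chromium) | Cl[Cr](Cl)CC1=C[C@@](C)([C@H](OC(C)=O)CC/C(C)=C\[C@@H]2OC(=O)[C@H](C)[C@@]2(O)C=O)[C@@H](OC(C)=O)CC1 | intermediate
34 | 2,14-diacetoxy-8,9-dihydroxybriara-5Z,11(20)-dien-19,7-olide | C=C1CC[C@H](OC(C)=O)[C@@]2(C)[C@H]1[C@@H](O)[C@@]1(O)[C@H](/C=C(/C)CC[C@H]2OC(C)=O)OC(=O)[C@@H]1C | intermediate
35 | (1S,2R,5Z,7S,8S,9R,10S,14S,17R)-2,9,14-triacetoxy-8-hydroxybriara-5,11(20)-dien-19,7-olide (CNP0187723.2) | C=C1CC[C@H](OC(C)=O)[C@@]2(C)[C@H]1[C@@H](OC(C)=O)[C@@]1(O)[C@H](/C=C(/C)CC[C@H]2OC(C)=O)OC(=O)[C@@H]1C | target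

## Step count and least certain steps

Total: 23 steps. Longest linear sequence: 14 steps (steps 10–18, then 19–23; the ring A branch, steps 1–9 then 19–23, is equally long).

Step 22 (key step). The most likely failure is poor facial selectivity: attack on the ring A face that carries the C2 branch (cis ring fusion), or reaction of a chelated aldehyde rotamer (C9 epimer). The chair, the aldehyde rotamer and the ring A face must all agree inside a strained ten-membered transition state. Intermolecular addition (oligomerisation) and α-ketol rearrangement of the α-hydroxy aldehyde are further risks. Fallback, setting out from 12 and 28 and returning at 34: the order of the two unions is reversed, so that the C9–C10 bond is made between separate fragments, where only the C1 substituents choose the ring A face. Alcohol 12 is converted (CBr4, PPh3) into the ring A allylic bromide F1, and 28 is oxidised (Swern conditions on the silyl ether) to the lactone aldehyde F2. An intermolecular Nozaki–Hiyama allylation (CrCl2, THF; the alkenyl iodide is inert without nickel) gives the homoallylic alcohol F3. Hydroboration with dicyclohexylborane, which should select the monosubstituted vinyl group over the hindered 1,1-disubstituted methylene, gives the alkylborane F4. Ring B is then closed at C4–C5 by an intramolecular B-alkyl Suzuki–Miyaura coupling (Pd(dppf)Cl2, AsPh3, Cs2CO3, high dilution) to give 34.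

Step 3. The risk is insufficient enantioselection at C2, because the nucleophile is a hindered carbon that becomes quaternary and the new stereocentre lies outside the ring. Fallback, setting out from 5 and 4 and returning at 7: the addition is run with an achiral ligand (1,4-bis(diphenylphosphino)butane) to give the racemic dione F5. The reduction of step 4 then fixes C1 and C14 by reagent control whatever the configuration at C2, and 7 is separated by chromatography from its C2 epimer F6.

Step 9. The risk is incomplete or unselective equilibration of the two allylic alcohols, or ionisation and dehydration of the perrhenate ester. Fallback, setting out from 11 and returning at 12: thionyl chloride in Et2O converts 11 with allylic transposition (SNi′) into the primary allylic chloride F7; displacement with HCO2Cs in DMF gives the formate F8; selective methanolysis of the formate (KHCO3, MeOH, 0 °C; the acetates survive) gives 12.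

Step 18. The risk is formation of the wrong C17 epimer, protonation of the enolate before it cyclises, or reductive loss of the α-acyloxy group of the ketone. Fallback, setting out from 21 and returning at 28: the lactone is built in two separate bond-forming events under chelation control. Alcohol 21 is protected (4-methoxybenzyl trichloroacetimidate, cat. La(OTf)3) as the 4-methoxybenzyl ether F9. Acetonide hydrolysis gives the diol F10, selective silylation the triethylsilyl ether F11, and Dess–Martin oxidation the ketone F12. A zinc Reformatsky reaction with ethyl 2-bromopropanoate, in which zinc is chelated between the ketone and the ether oxygen and the nucleophile enters from the side of the C7 hydrogen, gives the hydroxy ester F13. DDQ frees O7, which lactonises to 28; C17 epimers are separated at that stage.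

Step 21. The risk is sluggish silyl exchange of the hindered, neopentyl-like silyl ether, or methylthiomethyl ether formation at the tertiary hydroxyl. Fallback, setting out from 31 and returning at 32: the silyl ether is cleaved with HF·pyridine to the primary alcohol F14, which is oxidised with TEMPO and PhI(OAc)2, a method selective for primary alcohols and compatible with the allylic bromide.

## Further compounds

F1 | step 22 | (1S,2R)-2-[(1R)-1-acetoxyprop-2-en-1-yl]-4-(bromomethyl)-2-methylcyclohex-3-en-1-yl acetate | BrCC1=C[C@@](C)([C@H](OC(C)=O)C=C)[C@@H](OC(C)=O)CC1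
F2 | step 22 | (2S,3S,4R)-3-hydroxy-2-[(1Z)-2-iodoprop-1-en-1-yl]-4-methyl-5-oxooxolane-3-carbaldehyde | I/C(C)=C\[C@@H]1OC(=O)[C@H](C)[C@@]1(O)C=O
F3 | step 22 | intermolecular allylation product: ring A with C11(20) methylene, C2 acetoxyallyl branch and C10 bonded to the C9 carbinol of the iodoalkenyl lactone | C=C1CC[C@H](OC(C)=O)[C@@]([C@@H](C=C)OC(C)=O)(C)[C@H]1[C@@H](O)[C@@]1(O)[C@H](/C=C(/C)I)OC(=O)[C@@H]1C
F4 | step 22 | C4 dicyclohexylborane derived from F3 | C=C1CC[C@H](OC(C)=O)[C@@]([C@@H](CCB(C2CCCCC2)C2CCCCC2)OC(C)=O)(C)[C@H]1[C@@H](O)[C@@]1(O)[C@H](/C=C(/C)I)OC(=O)[C@@H]1C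
F5 | step 3 | racemic 2-[1-[(4-methoxyphenyl)methoxy]prop-2-en-1-yl]-2-methylcyclohexane-1,3-dione | O=C1CCCC(=O)C1(C)C(OCc1ccc(OC)cc1)C=C
F6 | step 3 | (2R,3S)-3-hydroxy-2-[(1S)-1-[(4-methoxyphenyl)methoxy]prop-2-en-1-yl]-2-methylcyclohexan-1-one | O=C1CCC[C@H](O)[C@]1(C)[C@@H](OCc1ccc(OC)cc1)C=C
F7 | step 9 | (1S,2R)-2-[(1R)-1-acetoxyprop-2-en-1-yl]-4-(chloromethyl)-2-methylcyclohex-3-en-1-yl acetate | ClCC1=C[C@@](C)([C@H](OC(C)=O)C=C)[C@@H](OC(C)=O)CC1
F8 | step 9 | (1S,2R)-2-[(1R)-1-acetoxyprop-2-en-1-yl]-4-(formyloxymethyl)-2-methylcyclohex-3-en-1-yl acetate | O=COCC1=C[C@@](C)([C@H](OC(C)=O)C=C)[C@@H](OC(C)=O)CC1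
F9 | step 18 | (4S)-4-[(1S,2Z)-3-iodo-1-[(4-methoxyphenyl)methoxy]but-2-en-1-yl]-2,2-dimethyl-1,3-dioxolane | I/C(C)=C\[C@H](OCc1ccc(OC)cc1)[C@@H]1COC(C)(C)O1
F10 | step 18 | (2S,3S,4Z)-5-iodo-3-[(4-methoxyphenyl)methoxy]hex-4-ene-1,2-diol | I/C(C)=C\[C@H](OCc1ccc(OC)cc1)[C@@H](O)CO
F11 | step 18 | (2S,3S,4Z)-5-iodo-3-[(4-methoxyphenyl)methoxy]-1-[(triethylsilyl)oxy]hex-4-en-2-ol | I/C(C)=C\[C@H](OCc1ccc(OC)cc1)[C@@H](O)CO[Si](CC)(CC)CC
F12 | step 18 | (3S,4Z)-5-iodo-3-[(4-methoxyphenyl)methoxy]-1-[(triethylsilyl)oxy]hex-4-en-2-one | I/C(C)=C\[C@H](OCc1ccc(OC)cc1)C(=O)CO[Si](CC)(CC)CC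
F13 | step 18 | ethyl ester of the open-chain hydroxy acid of 28 with O7 as its 4-methoxybenzyl ether | CCOC(=O)[C@H](C)[C@@](O)(CO[Si](CC)(CC)CC)[C@@H](OCc1ccc(OC)cc1)/C=C(/C)I
F14 | step 21 | 2,14-diacetoxy-20-bromo-8,9-dihydroxy-9,10-secobriara-5Z,10-dien-19,7-olide | BrCC1=C[C@@](C)([C@H](OC(C)=O)CC/C(C)=C\[C@@H]2OC(=O)[C@H](C)[C@@]2(O)CO)[C@@H](OC(C)=O)CC1
A1 | alternative 1 | 5,6-seco diene for ring-closing metathesis (C5 isopropenyl-type olefin and C6 vinyl group on the finished ring A and lactone) | C=C1CC[C@H](OC(C)=O)[C@@]([C@@H](CCC(C)=C)OC(C)=O)(C)[C@H]1[C@@H](OC(C)=O)[C@@]1(O)[C@H](C=C)OC(=O)[C@@H]1C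
A2 | alternative 2 | fourteen-membered 1,2-epoxy-cembra-5Z,10E-dienolide (1,10-seco precursor of the transannular cyclisation) | C/C1=C\[C@@H](OC(C)=O)[C@@]2(O)[C@H](/C=C(/C)CC[C@H]3O[C@@]3(C)[C@@H](OC(C)=O)CC1)OC(=O)[C@@H]2C
A3 | alternative 3 | thirteen-membered α-allyloxy ketone (C9–O–C20 ether; C8 ketone; C7 silyl ether) for [2,3]-Wittig ring contraction | C/C1=C/[C@H](O[Si](C)(C)C(C)(C)C)C(=O)COCC2=C[C@@](C)([C@H](OC(C)=O)CC1)[C@@H](OC(C)=O)CC2
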